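**Retrosynthetic overview**

- The diene side chain is cut back by two olefinations to a C12 aldehyde, held as a lactol/acetal ring with the C8 hydroxyl. The C7 carbinol comes from a C7 ketone, the C6 angelate from a 6α-hydroxy-7-ketone, and C5–H plus C6–O from a Δ5-7-ketone.
- Feature used: in ring B the C7 secondary carbinol next to the C8 tertiary carbinol (bearing methyl C17) is a masked acyloin, and C9 is epimerisable while C8 is a ketone. The C7–C8 bond is therefore cut to a C7 aldehyde (as the C5=C6 enal) and a C8 methyl ketone, and ring B is closed by a carbene-catalysed benzoin reaction that funnels both C9 epimers.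
- The keto enal comes from ring A: C10 by decarboxylative asymmetric allylation of 2,2,6-trimethylcyclohexanone, C6–C7 by ethoxyacetylide addition at C5 and Meyer–Schuster shift. The allyl group is then cut to the C8 aldehyde, C9 is allylated through the enamine, methyl C17 is added and the oxidation levels are adjusted.
- Ring order: ring A is bought with the starting ketone and ring B is closed in step 10. The only other ring is a temporary oxolane acetal (C8–O–C12) that serves as protection in steps 11–16.

Key step: step 10

Assumption 1: the sense of induction in step 2 is taken from the parent 2-methylcyclohexanone case, where the (S)-ligand gives the (S)-ketone; the 6,6-dimethyl group does not change the CIP order at the new centre, so the (R)-ligand is written for the (R)-ketone.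

Assumption 2: which enantiomer of the aminoindanol triazolium salt is matched with C10 cannot be predicted safely; whichever a test run shows to be the matched one is used.

Design remark 1: the C9 arm is carried as an allyl group (C11, C12 and one carbon lost later as formaldehyde), so that C12 reaches the aldehyde level by ozonolysis and not by hydride reduction next to the angelate.

Design remark 2: C9 is allylated while C8 is still an aldehyde, where C9 is the only α-carbon, because a C8 methyl ketone would enolise toward methyl C17.

Labdane numbering is used for positions throughout.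

**Route**

Step 1
Reactants: 1 2,2,6-trimethylcyclohexanone; 2 allyl chloroformate
Product: 4 allyl 2,6,6-trimethylcyclohex-1-en-1-yl carbonate, via lithium enolate 3 (not isolated)
Conditions: LiN(SiMe3)2, THF, 0 °C; then 2, −78 → 25 °C
Reagents that add atoms: none
Why: O-acylation of the only possible enolate (one enolisable carbon) with a chloroformate gives the allyl enol carbonate, and the stereocentre of 1 is erased.

Step 2
Reactants: 4 allyl 2,6,6-trimethylcyclohex-1-en-1-yl carbonate
Product: 5 (R)-2-allyl-2,6,6-trimethylcyclohexanone
Conditions: Pd2(dba)3 (2.5 mol%), (R)-4-tert-butyl-2-[2-(diphenylphosphino)phenyl]-4,5-dihydrooxazole (6 mol%), THF, 25 °C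
Reagents that add atoms: none
Why: Decarboxylative asymmetric allylic alkylation (Tsuji allylation): zerovalent palladium ionises the carbonate, CO2 is lost, and the allylpalladium enolate recombines at carbon on the face chosen by the PHOX ligand, which sets the quaternary C10 as (R).

Step 3
Reactants: 5 (R)-2-allyl-2,6,6-trimethylcyclohexanone; 6 ethoxyacetylene
Product: 7 (2R)-2-allyl-1-(ethoxyethynyl)-2,6,6-trimethylcyclohexan-1-ol (both carbinol epimers)
Conditions: 6, n-BuLi, THF, −78 °C; then 5, −78 → 25 °C
Reagents that add atoms: none
Why: 1,2-Addition of a lithium alkynide, a slim nucleophile that can still reach a non-enolisable ketone flanked by two quaternary carbons; the new C5 carbinol centre is removed in step 4, so both epimers are used.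

Step 4
Reactants: 7 (2R)-2-allyl-1-(ethoxyethynyl)-2,6,6-trimethylcyclohexan-1-ol
Product: 8 ethyl 2-[(2R)-2-allyl-2,6,6-trimethylcyclohexylidene]acetate (both alkene isomers)
Conditions: Sc(OTf)3 (5 mol%), EtOH (5 equiv), CH2Cl2, 25 °C
Reagents that add atoms: none
Why: Meyer–Schuster rearrangement of the ethoxyalkynyl carbinol to the conjugated ester, free of the Rupe pathway because neither neighbour of C5 carries hydrogen; both alkene isomers are expected and are carried on together.

Step 5
Reactants: 8 ethyl 2-[(2R)-2-allyl-2,6,6-trimethylcyclohexylidene]acetate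
Product: 9 ethyl 2-[(2R)-2,6,6-trimethyl-2-(2-oxoethyl)cyclohexylidene]acetate
Conditions: OsO4 (2 mol%), NaIO4, 2,6-lutidine, dioxane–H2O, 25 °C
Reagents that add atoms: osmium tetroxide, O=[Os](=O)(=O)=O; sodium periodate, [Na+].[O-]I(=O)(=O)=O
Why: Lemieux–Johnson cleavage: the monosubstituted alkene is dihydroxylated and cleaved while the electron-poor, doubly neopentyl enoate alkene is left, giving the C8 aldehyde whose only α-carbon is C9.

Step 6
Reactants: 9 ethyl 2-[(2R)-2,6,6-trimethyl-2-(2-oxoethyl)cyclohexylidene]acetate; 10 allyl bromide
Product: 14 ethyl 2-[(2R)-2,6,6-trimethyl-2-(1-oxopent-4-en-2-yl)cyclohexylidene]acetate (both C9 epimers), via pyrrolidine enamine 11 (not isolated), via N-allyl enammonium bromide 12 (not isolated), via C-allyl iminium bromide 13 (not isolated)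
Conditions: pyrrolidine, MgSO4, PhMe, 25 °C, concentrate; then 10, MeCN, 25 → 80 °C; then H2O, 25 °C
Reagents that add atoms: water, O
Why: Stork enamine alkylation in its allyl form: the enamine is alkylated on nitrogen, a 3-aza-Cope shift moves the allyl group to C9 (the one α-position of the aldehyde) regardless of the neighbouring quaternary C10, and hydrolysis frees the aldehyde; C9 is formed as both epimers on purpose, since it is equilibrated in step 10.

Step 7
Reactants: 14 ethyl 2-[(2R)-2,6,6-trimethyl-2-(1-oxopent-4-en-2-yl)cyclohexylidene]acetate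
Product: 15 ethyl 2-[(2R)-2-(2-hydroxyhex-5-en-3-yl)-2,6,6-trimethylcyclohexylidene]acetate (isomer mixture)
Conditions: MeMgBr, THF, −78 → −20 °C
Reagents that add atoms: methylmagnesium bromide, C[Mg]Br
Why: Grignard addition to the aldehyde, far faster than attack on the hindered conjugated ester, brings in methyl C17; the C8 carbinol epimers are both oxidised in step 9.

Step 8
Reactants: 15 ethyl 2-[(2R)-2-(2-hydroxyhex-5-en-3-yl)-2,6,6-trimethylcyclohexylidene]acetate
Product: 16 3-[(1R)-2-(2-hydroxyethylidene)-1,3,3-trimethylcyclohexyl]hex-5-en-2-ol (isomer mixture)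
Conditions: i-Bu2AlH (4 equiv), CH2Cl2, −78 → 0 °C
Reagents that add atoms: none
Why: Aluminium hydride 1,2-reduction of the enoate to the allylic alcohol; the isolated alkene is inert and no lasting stereocentre is formed.

Step 9
Reactants: 16 3-[(1R)-2-(2-hydroxyethylidene)-1,3,3-trimethylcyclohexyl]hex-5-en-2-ol
Product: 17 keto enal 3-[(1R)-1,3,3-trimethyl-2-(2-oxoethylidene)cyclohexyl]hex-5-en-2-one (C7 aldehyde, C8 methyl ketone, both C9 epimers, both enal isomers)
Conditions: Dess–Martin periodinane (3 equiv), NaHCO3, CH2Cl2, 0 → 25 °C
Reagents that add atoms: none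
Why: Dess–Martin oxidation of the secondary and the allylic primary alcohol in one operation under buffered, non-enolising conditions gives the methyl ketone and the enal.

Step 10
Reactants: 17 keto enal (C7 aldehyde, C8 methyl ketone, both C9 epimers)
Product: 18 ring B α-hydroxy enone (Δ5-7-ketone, 8α-hydroxy-8β-methyl, 9α-H with the allyl arm β, 10β-methyl)
Conditions: cis-2-(pentafluorophenyl)-5a,10b-dihydro-4H,6H-indeno[2,1-b][1,2,4]triazolo[4,3-d][1,4]oxazin-2-ium tetrafluoroborate (15 mol%; the enantiomer matched with C10), DBU (30 mol%), PhMe, 25 °C, Ar; recovered (E)-17 re-equilibrated (cat. I2, hν) and resubmitted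
Reagents that add atoms: none
Why: The carbene released from the triazolium salt adds to the C7 aldehyde of the (Z)-enal (formyl group on the C10 side), a proton shift gives the enaminol that acts as an acyl anion at C7, and this carbon attacks the C8 ketone; proton transfer and loss of the carbene leave the tertiary α-ketol. The closest known reaction type is the triazolium-catalysed intramolecular crossed aldehyde–ketone benzoin reaction, the cis C5=C6 bond of the enal taking the place that the aryl ring holds in the ortho-substituted benzaldehydes commonly cyclised this way. Ring B closes by 6-exo-trig attack of C7 on the ketone carbon. C8 is set in the hydrogen-bonded transition state, in which the ketone oxygen sits beside the enol hydroxyl and so ends equatorial (8α-OH) with methyl C17 axial (β), the matched chiral carbene reinforcing this face; C9 is set by selection between the two epimers of 17, which interconvert by enolisation under DBU, the one with the allyl arm pseudo-equatorial in the half-chair (9α-H) being expected to close faster because an axial arm would clash with the axial substituent on C7 of the adduct. The step needs acyl-anion reactivity to win over homoenolate, redox and aldol pathways: bonding through C5 would need a four-membered ring and C5 is shielded by two quaternary neighbours, the electron-poor N-pentafluorophenyl carbene favours the acyl-anion mode, and the amidine base at 25 °C is meant to keep enolate aldol closure and retro-benzoin slow. The (E)-enal cannot reach the ketone; it is expected to be fed in by reversible carbene addition (rotation about C5–C6 in the adduct), and any that is recovered is recycled as given in the conditions.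

Step 11
Reactants: 18 ring B α-hydroxy enone
Product: 20 lactol (C12 hemiacetal closed onto O8, both anomers, enone kept), via hydroxy aldehyde 19 (not isolated)
Conditions: O3, CH2Cl2, −78 °C (Sudan Red 7B end point); then PPh3, −78 → 25 °C
Reagents that add atoms: ozone, [O-][O+]=O
Why: Ozonolysis with reductive work-up: ozone takes the electron-rich terminal alkene in preference to the hindered enone alkene, and the C12 aldehyde closes onto the equatorial 8α-hydroxyl as a five-membered lactol.

Step 12
Reactants: 20 lactol
Product: 21 cyclic methyl acetal (12-methoxy-8α,12-epoxy, Δ5-7-ketone, both anomers)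
Conditions: MeOH, pyridinium p-toluenesulfonate (cat.), 25 °C
Reagents that add atoms: methanol, CO
Why: Acid-catalysed acetal exchange of the lactol with methanol gives the mixed cyclic acetal, which masks C12 and the C8 hydroxyl at once; the anomeric centre is a mixture and is removed in step 16.

Step 13
Reactants: 21 cyclic methyl acetal
Product: 23 6α-hydroxy-7-ketone (5α-H, trans ring fusion, acetal kept), via 6α-hydroperoxide 22 (not isolated)
Conditions: Mn(dpm)3 (dpm = 2,2,6,6-tetramethylheptane-3,5-dionate, 10 mol%), PhSiH3, O2 (1 atm), i-PrOH–CH2Cl2, 0 °C; then P(OEt)3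
Reagents that add atoms: dioxygen, O=O
Why: Mukaiyama-type reductive α-hydroxylation: hydrogen-atom transfer from a manganese hydride to C5 on the α-face (the β-face is screened by the C10 and 4β methyl groups) gives the trans ring fusion and a C6 radical next to the ketone, which takes up O2 on the same open face to give the equatorial 6α-hydroperoxide, reduced by the phosphite.

Step 14
Reactants: 23 6α-hydroxy-7-ketone; 24 angelic acid
Product: 25 6α-angeloyloxy-7-ketone (acetal kept)
Conditions: 24, 2,4,6-trichlorobenzoyl chloride, Et3N, PhMe, 25 °C, filter; then 23, PhMe, 80 °C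
Reagents that add atoms: none
Why: Yamaguchi esterification: the only free hydroxyl (6α) attacks the angeloyl carbonyl of the mixed anhydride, the trichlorobenzoyl carbonyl being shielded, and leaving out any nucleophilic catalyst is meant to keep the (Z)-enoate from isomerising to the tiglate.

Step 15
Reactants: 25 6α-angeloyloxy-7-ketone
Product: 26 6α-angeloyloxy-7β-alcohol (acetal kept)
Conditions: NaBH4, CeCl3·7H2O, MeOH, −40 °C
Reagents that add atoms: none
Why: Borohydride reduction under Luche conditions: hydride attacks the C7 ketone axially from the α-face, away from the axial 8β-methyl, to give the equatorial 7β-alcohol, and the cold buffered medium is meant to prevent acyl shift from O6.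

Step 16
Reactants: 26 6α-angeloyloxy-7β-alcohol
Product: 27 lactol (C12 hemiacetal on O8, 6α-angelate, 7β-OH)
Conditions: AcOH–H2O–THF, 40 °C
Reagents that add atoms: water, O
Why: Mild acid hydrolysis of the cyclic methyl acetal to the lactol; the angelate and the alcohols are expected to be stable to aqueous acetic acid.

Step 17
Reactants: 27 lactol; 28 2-(triphenylphosphoranylidene)propanal
Product: 30 (12E)-enal (C12=C13, C14 aldehyde, free 8α-OH, 7β-OH, 6α-angelate), via hydroxy aldehyde 29 (not isolated)
Conditions: 28 (2 equiv), PhMe, 100 °C
Reagents that add atoms: none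
Why: Wittig olefination of the open hydroxy-aldehyde form of the lactol with a stabilised formyl ylide gives the (E)-trisubstituted enal and frees the 8α-hydroxyl; the α-branched enal formed is too unreactive to be homologated a second time.

Step 18
Reactants: 30 (12E)-enal
Product: 31 target CNP0189082.1
Conditions: Zn, CH2Br2, TiCl4, THF (reagent aged at 5 °C); then 30, CH2Cl2, 0 → 25 °C
Reagents that add atoms: dibromomethane, BrCBr
Why: Lombardo methylenation, a non-basic zinc–titanium methylene reagent that converts the aldehyde to the terminal alkene C14=C15 without epimerising, migrating or cleaving the angelate and without hydroxyl protection.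

**Compound list**

1 | 2,2,6-trimethylcyclohexanone (racemic) | CC1CCCC(C)(C)C1=O | starting material
2 | allyl chloroformate | C=CCOC(Cl)=O | starting material
3 | lithium 2,6,6-trimethylcyclohex-1-en-1-olate | [Li+].[O-]C1=C(C)CCCC1(C)C | intermediate (not isolated)
4 | allyl 2,6,6-trimethylcyclohex-1-en-1-yl carbonate | C=CCOC(=O)OC1=C(C)CCCC1(C)C | intermediate
5 | (R)-2-allyl-2,6,6-trimethylcyclohexanone | C=CC[C@@]1(C)CCCC(C)(C)C1=O | intermediate
6 | ethoxyacetylene | CCOC#C | starting material
7 | (2R)-2-allyl-1-(ethoxyethynyl)-2,6,6-trimethylcyclohexan-1-ol, both carbinol epimers | C=CC[C@@]1(C)CCCC(C)(C)C1(O)C#COCC | intermediate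
8 | ethyl 2-[(2R)-2-allyl-2,6,6-trimethylcyclohexylidene]acetate, both alkene isomers | C=CC[C@@]1(C)CCCC(C)(C)C1=CC(=O)OCC | intermediate
9 | ethyl 2-[(2R)-2,6,6-trimethyl-2-(2-oxoethyl)cyclohexylidene]acetate | O=CC[C@@]1(C)CCCC(C)(C)C1=CC(=O)OCC | intermediate
10 | allyl bromide | C=CCBr | starting material
11 | pyrrolidine enamine of 9 | C(=CN2CCCC2)[C@@]1(C)CCCC(C)(C)C1=CC(=O)OCC | intermediate (not isolated)
12 | N-allyl enammonium bromide | [Br-].C=CC[N+]2(CCCC2)C=C[C@@]1(C)CCCC(C)(C)C1=CC(=O)OCC | intermediate (not isolated)
13 | C-allyl iminium bromide | [Br-].C=CCC(C=[N+]2CCCC2)[C@@]1(C)CCCC(C)(C)C1=CC(=O)OCC | intermediate (not isolated)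
14 | ethyl 2-[(2R)-2,6,6-trimethyl-2-(1-oxopent-4-en-2-yl)cyclohexylidene]acetate, both C9 epimers | C=CCC(C=O)[C@@]1(C)CCCC(C)(C)C1=CC(=O)OCC | intermediate
15 | ethyl 2-[(2R)-2-(2-hydroxyhex-5-en-3-yl)-2,6,6-trimethylcyclohexylidene]acetate, isomer mixture | C=CCC(C(C)O)[C@@]1(C)CCCC(C)(C)C1=CC(=O)OCC | intermediate
16 | 3-[(1R)-2-(2-hydroxyethylidene)-1,3,3-trimethylcyclohexyl]hex-5-en-2-ol, isomer mixture | C=CCC(C(C)O)[C@@]1(C)CCCC(C)(C)C1=CCO | intermediate
17 | keto enal 3-[(1R)-1,3,3-trimethyl-2-(2-oxoethylidene)cyclohexyl]hex-5-en-2-one; drawn as the reactive (Z)-isomer, the (E)-isomer and both C9 epimers are present | C=CCC(C(C)=O)[C@@]1(C)CCCC(C)(C)/C1=C/C=O | intermediate (key-step precursor)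
18 | ring B α-hydroxy enone: Δ5-7-ketone, 8α-hydroxy-8β-methyl, 9α-H with β-allyl arm, 10β-methyl | C=CC[C@H]1[C@](C)(O)C(=O)C=C2C(C)(C)CCC[C@@]21C | intermediate (key-step product)
19 | open hydroxy aldehyde (C12 aldehyde, 8α-OH, Δ5-7-ketone) | O=CC[C@H]1[C@](C)(O)C(=O)C=C2C(C)(C)CCC[C@@]21C | intermediate (not isolated)
20 | lactol: 12-hydroxy-8α,12-epoxy-Δ5-7-ketone, both anomers | OC3C[C@H]1[C@](C)(O3)C(=O)C=C2C(C)(C)CCC[C@@]21C | intermediate
21 | cyclic methyl acetal: 12-methoxy-8α,12-epoxy-Δ5-7-ketone, both anomers | COC3C[C@H]1[C@](C)(O3)C(=O)C=C2C(C)(C)CCC[C@@]21C | intermediate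
22 | 6α-hydroperoxy-7-ketone, 5α-H | COC3C[C@H]1[C@](C)(O3)C(=O)[C@H](OO)[C@H]2C(C)(C)CCC[C@@]21C | intermediate (not isolated)
23 | 6α-hydroxy-7-ketone, 5α-H, acetal kept | COC3C[C@H]1[C@](C)(O3)C(=O)[C@H](O)[C@H]2C(C)(C)CCC[C@@]21C | intermediate
24 | angelic acid, (Z)-2-methylbut-2-enoic acid | OC(=O)/C(C)=C\C | starting material
25 | 6α-angeloyloxy-7-ketone, acetal kept | COC3C[C@H]1[C@](C)(O3)C(=O)[C@H](OC(=O)/C(C)=C\C)[C@H]2C(C)(C)CCC[C@@]21C | intermediate
26 | 6α-angeloyloxy-7β-alcohol, acetal kept | COC3C[C@H]1[C@](C)(O3)[C@@H](O)[C@H](OC(=O)/C(C)=C\C)[C@H]2C(C)(C)CCC[C@@]21C | intermediate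
27 | lactol: 12-hydroxy-8α,12-epoxy, 6α-angelate, 7β-OH | OC3C[C@H]1[C@](C)(O3)[C@@H](O)[C@H](OC(=O)/C(C)=C\C)[C@H]2C(C)(C)CCC[C@@]21C | intermediate
28 | 2-(triphenylphosphoranylidene)propanal | CC(C=O)=P(c1ccccc1)(c1ccccc1)c1ccccc1 | starting material
29 | open hydroxy aldehyde (C12 aldehyde, 8α-OH, 7β-OH, 6α-angelate) | O=CC[C@H]1[C@](C)(O)[C@@H](O)[C@H](OC(=O)/C(C)=C\C)[C@H]2C(C)(C)CCC[C@@]21C | intermediate (not isolated)
30 | (12E)-enal: C12=C13, C14 aldehyde, 6α-angelate, 7β-OH, 8α-OH | O=C/C(C)=C/C[C@H]1[C@](C)(O)[C@@H](O)[C@H](OC(=O)/C(C)=C\C)[C@H]2C(C)(C)CCC[C@@]21C | intermediate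
31 | CNP0189082.1: 6α-angeloyloxy-7β,8α-dihydroxy-(12E)-labda-12,14-diene | C=C/C(C)=C/C[C@H]1[C@](C)(O)[C@@H](O)[C@H](OC(=O)/C(C)=C\C)[C@H]2C(C)(C)CCC[C@@]21C | target

Total step count: 18
Longest linear sequence: 18 steps (from 1; all other building blocks are bought)

**Steps most likely to fail**

Step 10 (benzoin closure). Several things may go wrong. The enolisation toward C9 that the stereoconvergence relies on may be slow next to the quaternary C10, so that the reaction becomes a resolution of the C9 epimers. The same enol may close onto the aldehyde in a five-membered aldol. Attack may take place on the other ketone face, which would put methyl C17 equatorial, or through the epimer with an axial arm. The (E)-enal may not be fed in. The fallback makes the C7–C8 bond reductively and sets out from keto enal 17. Ketyl–carbonyl pinacol cyclisation with SmI2 in THF–t-BuOH at −78 °C, a known way to close cyclohexane-1,2-diols from keto aldehydes through a samarium chelate, should give the 7,8-diol F1. Oxidation of its allylic C7 carbinol with MnO2 in CH2Cl2 returns to α-hydroxy enone 18. No base is present in this variant, so the C9 epimers of 17 do not interconvert and the diol isomers are separated after cyclisation.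

Step 13 (reductive α-hydroxylation). Hydrogen-atom transfer to C5, which lies between two quaternary carbons, may be too slow, or the C6 radical may be reduced before it captures oxygen, giving the plain saturated ketone. The fallback sets out from acetal 21. Hydrogenation over Pd/C (H2, EtOAc), with hydrogen delivered from the open α-face, should give the trans-fused saturated ketone F2. Deprotonation with KN(SiMe3)2 in THF at −78 °C gives its potassium enolate F3, formed and used in the flask; C6 is the only enolisable position because C8 is quaternary. Hydroxylation with 2-(phenylsulfonyl)-3-phenyloxaziridine on the α-face returns to 6α-hydroxy ketone 23.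

Step 14 (angeloylation). The hindered 6α-hydroxyl may acylate slowly, and during a slow reaction the angeloyl group may isomerise to tigloyl or the α-ketol may shift its carbonyl by enediol tautomerism. The fallback builds the (Z)-alkene after the ester bond and sets out from 23. Esterification with 2-[bis(2,2,2-trifluoroethoxy)phosphoryl]propanoic acid and N,N'-dicyclohexylcarbodiimide should give the phosphonate ester F4. Still–Gennari olefination with acetaldehyde (KN(SiMe3)2, 18-crown-6, THF, −78 °C; the phosphonate carbon is by far the most acidic site) returns to angelate 25 with the (Z)-geometry.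

**Further compounds**

F1 | step 10 | 7,8-diol: 9β-allyl-8α-hydroxy-8β-methyl-Δ5-en-7-ol, C7 configuration not needed | C=CC[C@H]1[C@](C)(O)C(O)C=C2C(C)(C)CCC[C@@]21C
F2 | step 13 | saturated 7-ketone, 5α-H, acetal kept | COC3C[C@H]1[C@](C)(O3)C(=O)C[C@H]2C(C)(C)CCC[C@@]21C
F3 | step 13 | potassium 6-en-7-olate of F2 | [K+].COC3C[C@H]1[C@](C)(O3)C([O-])=C[C@H]2C(C)(C)CCC[C@@]21C
F4 | step 14 | 6α-{2-[bis(2,2,2-trifluoroethoxy)phosphoryl]propanoyloxy}-7-ketone, acetal kept | COC3C[C@H]1[C@](C)(O3)C(=O)[C@H](OC(=O)C(C)P(=O)(OCC(F)(F)F)OCC(F)(F)F)[C@H]2C(C)(C)CCC[C@@]21C
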